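**Late readings.** Late in Tuesday's run the bis adduct is still sinking, 43% at 5.00 min and 34% at 8.00 min. Look earlier, though: at 1.00 min Tuesday's three readings total 68.0%.

| setting | Sunday's | Wednesday's | Tuesday's | flask |
|---|---|---|---|---|
| starting material | 10 mM | 15 mM | 20 mM | 20 mM |
| partner | 2.5 equiv | 2.5 equiv | 3.8 equiv | 2.50 equiv |
| remark | run made earlier | run made earlier | run made earlier |  |
| time |  |  |  | 10 min |

| run | time / min | starting material / % | first product / % | bis adduct / % |
|---|---|---|---|---|
| Sunday's | 0.667 | 15 | 13 | 29 |
| Sunday's | 1.33 | 1 | 2 | 34 |
| Sunday's | 3.00 | 2 | 2 | 36 |
| Sunday's | 8.00 | 0 | 4 | 29 |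
| Wednesday's | 1.00 | 5 | 3 | 46 |
| Wednesday's | 3.00 | 1 | 0 | 41 |
| Wednesday's | 5.00 | 3 | 0 | 38 |
| Wednesday's | 8.00 | 6 | 0 | 37 |
| Tuesday's | 1.00 | 4 | 2 | 62 |
| Tuesday's | 3.00 | 1 | 0 | 53 |
| Tuesday's | 5.00 | 0 | 0 | 43 |
| Tuesday's | 8.00 | 2 | 0 | 34 |

(each reading ± 2 percentage points)



1. how much starting material there is at 10 min, in percent of the starting material charged
2. how much first product there is at 10 min, in percent of the starting material charged
3. how much bis adduct there is at 10 min, in percent of the starting material charged
4. how much triple product there is at 10 min, in percent of the starting material charged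

**Bench rule.** You would say 2 equivalents make bis adduct, so 2.50 equiv covers this flask. But Sunday's and Wednesday's runs have equal equivalents. At 3.00 min Sunday's reads 36% bis adduct, and Wednesday's reads more at that time, 41%. So I read a race: capture follows the partner's concentration, and the missing route does not.

**The crossing.** Reckon a leftover partner as the charge less the starting material, a level taken after the first addition and before any capture. Wednesday's run reckons to 22.5 mM. At 1.00 min it holds 46% bis adduct and misses 46.0%, an even split. That leftover is the crossing partner, the level at which capture and the missing route run equal, a reading with its scatter. Leftover over crossing acts as a selectivity factor, so the captured share is leftover over leftover plus crossing. Sunday's leftover gives 40.0%, against a bis adduct reading of 36% at 3.00 min.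

**My reckoning.** This flask's leftover reckons to 30.0 mM, which is 1.33 crossings. So I expect 57.1% in bis adduct and whatever comes from it.

**The forecast.** It gives 0.5% starting material, 0.3% first product, 42% bis adduct and 57% triple product, on the ground of “The missing balance, taken as triple product”. Its bis adduct and triple product total 99.0%, more than my 57.1%.

**The result.** The flask gives 0% starting material, 0% first product, 34.8% bis adduct and 20.5% triple product. Bis adduct and triple product total 55.2%, against my 57.1%, and side product holds 44.8%.

    first product → side product (k = 0.0460 s⁻¹)
    partner + first product → bis adduct (k = 2.00 M⁻¹ s⁻¹)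
    partner + bis adduct → triple product (k = 0.0470 M⁻¹ s⁻¹)
    starting material + partner → first product (k = 2.80 M⁻¹ s⁻¹)

**The neighbour.** The same flask read at 2.5 min has the same leftover and crossing, so the reckoning again gives 57.1%. It holds 48.9% bis adduct and 6.29% triple product, together 55.2%, beside 44.7% side product.

The runs were computed with constants of no real substance, and the scatter is random.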